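Slowness marks the north-east run: the target drains over hours, from 10.5% at 0.500 h to 2.3% at 12.0 h. A broad peak of that kind can be located even with readings this far apart.

| flask | substrate | coupling partner | remark | time |
|---|---|---|---|---|
| north-east | 0.34 M (fed, over 2.5 min) | 0.90 M | run made earlier; the fed solution adds 1.0 times the starting volume |  |
| south | 0.75 M (fed, over 2.5 min) | 0.90 M | run made earlier; the fed solution adds 1.0 times the starting volume |  |
| flask | 0.50 M (fed, over 2.5 min) | 0.900 M | the fed solution adds 1.0 times the starting volume | 20 h |

- north-east (time / h: target / %): 0.133: 7.5; 0.500: 10.5; 2.50: 8.3; 12.0: 2.3
- south (time / h: target / %): 0.133: 4.9; 0.500: 6.8; 2.50: 4.6; 12.0: 2.4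

(readings scatter by 0.3 percentage points)

1. the moment within 20 h at which there is most target
2. the amount of target, in percent of the substrate charged, at that time

- every charge counts on the volume at the start, and the solution that is fed holds the whole dose

1. Peak time. In each earlier run the reading at 0.500 h is the highest , so the peak of this flask is placed near that time, bracketed by the readings at 0.133 h and 2.50 h.

2. First way. The charge exponent n is minus the slope of ln(percent of target) against ln[substrate] between two runs read at one time, with the feed and [coupling partner] held. The pair at 0.500 h gives n = 0.549. Carried from the north-east run to [substrate] = 0.50 M, it gives 8.50% for this flask.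

3. Second way. The pair at 8 min, readings that the first way did not use, gives an exponent of 0.538, hence 6.09% for this flask at that time. The rise from there to 0.500 h multiplies the reading by 1.40 in the north-east run and 1.39 in the south run. Their geometric mean gives 8.49%, but these factors bring back the readings at 0.500 h, so this figure is no independent check of 8.50%. The independent comparison is that of the two exponents.

4. Where they part. The two early exponents agree, but later pairs do not: 0.746 at 2.50 h and −0.0538 at 12.0 h. Those pairs are read after the peak and describe the fall, so they are set aside. The reckoning stands at about 8.50%, near 0.500 h.

5. The forecast gives 8.7% at 0.55 h, a little above this reckoning, and holds that “the peak time hardly depends on the substrate charge”.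

6. The flask gives 8.39% at 0.495 h.

    substrate ⇌ intermediate + leaving ligand (K = 2.70 × 10⁻⁵ M, k = 0.00264 s⁻¹)
    coupling partner + intermediate → target (k = 0.147 M⁻¹ s⁻¹)
    leaving ligand + target → side product (k = 0.0349 M⁻¹ s⁻¹)

7. The reckoned 8.50% stands 0.11 percentage points above the flask's value. Carried from that value with n to the neighbour flask with 0.12 M of substrate, the same rule gives 18.4%. That neighbour, with substrate the limiting reagent at 7.50 equiv of coupling partner, gives 20.2%, which is 1.8 points above the reckoning.

The numbers in the tables are calculated for an exercise, noise included.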